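The numbers of this flask are those of an exercise; the flask was simulated.

The acidic substrate meets the electrophile as its anion, and the question is how much of that pool, substrate and anion together, has been drained when the run stops.

common to all: acidic substrate 10 mM; free base 1.05 equiv; time 1.5 min

| run | electrophile |
|---|---|
| birch | 0.800 equiv |
| oak | 1.20 equiv |
| maple | 2.00 equiv |
| ash | 3.00 equiv |

1. amount of product at the end, in percent of the acidic substrate charged for birch, oak, maple, ash, in this order
2. how that number moves from the first to the last of them (falls all the way / falls, then rises / rises all the way / rises, then falls / hardly changes)

- product is meant together with its crystals
- solid, in amounts per volume of the solution: crystals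
- "hardly changes" means that all values lie within two and a half points (for a concentration: within two and a half percent of the largest)
- run time (birch): 1.5 min

Two times carry this reckoning of my own: the run of 1.5 min and the half-life of the pool. The electrophile consumes the anion with rate constant 1.39 M⁻¹ s⁻¹, and the balance with the free base, constant 32.8, keeps part of the pool as anion. Taking free base and substrate as equal, that part is the root of the constant over one plus the root, 85.1 %. With the electrophile held at its charge, the pool then decays as a pseudo-first-order species. In birch this gives 1.22 min: ln(2) over the rate constant, the charged electrophile and the anion share, the pool half-life.

The run is longer than that, and birch gets 1.23 pool half-lives. The count grows in step with the equivalents, so ash gets 4.61. With the electrophile held at its charge, the share drained after so many half-lives is 57.3 %, 72.1 %, 88.1 % and 95.9 % in recipe order. But the electrophile falls one for one with the pool, so the figures I commit to come from the second-order form of the same reckoning. Its reach is the rate constant times the anion share, the substrate charge and the run, 1.07; with e the equivalents of electrophile, g is the exponential of the reach times one less e, and the product share is e times g less one, over g less e. That gives 43.4 %, 58.8 %, 79.2 % and 91.8 %. The reckoning commits to a product that rises all the way, with ash ahead of birch.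

The forecast gives 43.5 %, 58.7 %, 78.1 % and 90.3 %, so rises all the way, and it sets aside the solid: "Crystals only hold product out of solution." For birch it stands below the share reckoned with the electrophile held.

The flasks give 43.4 %, 58.4 %, 78.1 % and 90.3 %, so rises all the way, as the forecast said.

    electrophile + anion → product (k1 = 1.39 M⁻¹ s⁻¹)
    acidic substrate + free base ⇌ protonated base + anion, settled at all times (K2 = 32.8)
    crystals ⇌ product, rate k3*(cs3 - [product]) while solid is left; crystals form when [product] > cs3 (cs3 = 6.9 mM, k3 = 2.91 s⁻¹)

Birch falls short through two causes acting together, the depletion of electrophile and the length of the run. Holding the electrophile at its charge lifts birch from 43.4 % to 57.1 %, and a run ten times as long lifts it to 77.6 %. The held figure stands beside the 57.3 % from the pool half-life. In ash, with 4.61 pool half-lives, the count gives 95.9 %, and holding the electrophile at its charge takes the product from 90.3 % to 94.6 %, so the depletion of electrophile is a part of the shortfall of ash, worth 4.2 percentage points.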